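**Plan**
1. Retrosynthesis: the butenolide C11=C12 bond and the C1–C15 bond (ring CH to the quaternary CMe2 carbon) are cut together. This leaves a 15-membered macrolactone 22 with Br on C12 (α to the lactone C=O) and a fluorine-marked alkene C11(F)=C15Me2 on C10. Further cuts: C1=C2 (ring-closing metathesis), the ester C18–O, C5–C6 (allylboration), C6–C7 with the CH3–C8 bond (carboalumination, hydroxymethylation) and C9–C10 (propargylation).
2. Enabling feature: in 22 the radical site C12 lies five atoms from C11 (via C18, O, C10), and C15 then lies six atoms from C1 (via C11, C12, C13, C14). One radical chain can therefore close the γ-lactone and the six-membered ring; the second closure also creates the 12-membered carbocycle (C1 to C11 plus C15) of the bicyclo[9.3.1] core.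
3. Forward order of rings: 15-membered lactone first; then, in one flask, γ-lactone, six-membered ring and 12-membered ring; loss of HF from C11/C12 turns the lactone into the butenolide.
4. Stereochemistry: C10 (R) from a chiral phosphoric acid-catalysed propargylation; C6 (S) from a chiral phosphoric acid-catalysed allylboration; 7E from syn-carboalumination; C1 (R) from the macrocycle-controlled 6-exo closure.

Key step: step 16

Locants used for all intermediates: C1 = CH that becomes bonded to CMe2; C2, C3 = CH2; C4 = C(=C20H2); C5 = CH2; C6 = CH(OAc); C7=C8 (C8 carries CH3); C9 = CH2; C10 = CH–O; C11, C12 = butenolide alkene carbons (C11 carries C10 and C15); C13, C14 = CH2; C15 = CMe2; C18 = lactone C=O.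

Assumption: 20, 21 and 22 are mixtures of epimers at the bromine-bearing carbon C12, and 22 is an E/Z mixture at C1=C2 (E drawn); both elements disappear in step 16.

(R)-TRIP and (S)-TRIP are the enantiomers of 3,3′-bis(2,4,6-triisopropylphenyl)-1,1′-binaphthyl-2,2′-diyl hydrogen phosphate.

**Step 1**
Reactants: 1 triethyl 2-fluoro-2-phosphonoacetate; 2 acetone
Product: 3 ethyl 2-fluoro-3-methylbut-2-enoate
Conditions: NaH, THF, 0 °C to rt
Reagents that add atoms: none
Why: Horner–Wadsworth–Emmons olefination of the symmetric ketone by the fluorinated phosphonate carbanion, which places fluorine on the future C11 with no alkene geometry to control.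

**Step 2**
Reactants: 3 ethyl 2-fluoro-3-methylbut-2-enoate
Product: 4 2-fluoro-3-methylbut-2-en-1-ol
Conditions: i-Bu2AlH (2.2 equiv), CH2Cl2, −78 to 0 °C; aqueous Rochelle salt
Reagents that add atoms: none
Why: 1,2-reduction of the α,β-unsaturated ester to the allylic alcohol by the aluminium hydride, the tetrasubstituted fluoroalkene being inert.

**Step 3**
Reactants: 4 2-fluoro-3-methylbut-2-en-1-ol
Product: 5 2-fluoro-3-methylbut-2-enal
Conditions: Dess–Martin periodinane, CH2Cl2, 0 °C to rt; used as a solution
Reagents that add atoms: none
Why: Dess–Martin oxidation of the primary allylic alcohol stops cleanly at the aldehyde.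

**Step 4**
Reactants: 5 2-fluoro-3-methylbut-2-enal; 6 allenylboronic acid pinacol ester
Product: 7 (4R)-5-fluoro-6-methylhept-5-en-1-yn-4-ol
Conditions: (R)-TRIP (10 mol %), 4 Å molecular sieves, toluene, −20 °C; aqueous work-up
Reagents that add atoms: none
Why: chiral phosphoric acid-catalysed propargylboration through a closed six-membered SE2′ transition state, the (R)-catalyst being chosen to direct attack to the Re face of the aldehyde and so set C10 as R.

**Step 5**
Reactants: 7 (4R)-5-fluoro-6-methylhept-5-en-1-yn-4-ol
Product: 8 tert-butyl{[(4R)-5-fluoro-6-methylhept-5-en-1-yn-4-yl]oxy}dimethylsilane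
Conditions: TBSCl, imidazole, DMF, rt
Reagents that add atoms: tert-butyldimethylsilyl chloride CC(C)(C)[Si](C)(C)Cl
Why: standard silylation protects the C10 hydroxyl through the organoaluminium, oxidation and acylation steps.

**Step 6**
Reactants: 8 silyl ether
Product: 9 (2E,5R)-5-(tert-butyldimethylsilyloxy)-6-fluoro-3,7-dimethylocta-2,6-dien-1-ol
Conditions: Me3Al (2.5 equiv), Cp2ZrCl2 (25 mol %), CH2Cl2, 0 °C to rt; then n-BuLi, −78 °C; then (CH2O)n, THF, rt; aqueous work-up
Reagents that add atoms: trimethylaluminium C[Al](C)C; formaldehyde (from paraformaldehyde) C=O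
Why: Negishi carboalumination adds CH3 and Al syn across the terminal alkyne (CH3 to the internal carbon), and the derived alanate is hydroxymethylated with retention, which fixes the 7E trisubstituted alkene.

**Step 7**
Reactants: 9 allylic alcohol
Product: 10 (2E,5R)-5-(tert-butyldimethylsilyloxy)-6-fluoro-3,7-dimethylocta-2,6-dienal
Conditions: MnO2, CH2Cl2, rt
Reagents that add atoms: none
Why: chemoselective MnO2 oxidation of the primary allylic alcohol to the enal without touching the alkene geometry.

**Step 8**
Reactants: 11 3-chloro-2-(chloromethyl)prop-1-ene (3 equiv); 12 vinylmagnesium bromide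
Product: 13 2-(chloromethyl)penta-1,4-diene
Conditions: CuI (5 mol %), THF, −20 to 0 °C
Reagents that add atoms: none
Why: copper-catalysed allylic substitution by the vinyl Grignard reagent, in which SN2 and SN2′ attack give the same product and excess dichloride suppresses double substitution.

**Step 9**
Reactants: 13 2-(chloromethyl)penta-1,4-diene; 14 2-isopropoxy-4,4,5,5-tetramethyl-1,3,2-dioxaborolane
Product: 15 4,4,5,5-tetramethyl-2-(2-methylidenepent-4-en-1-yl)-1,3,2-dioxaborolane
Conditions: Mg, THF, 0 °C to rt (Barbier mode); aqueous NH4Cl
Reagents that add atoms: none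
Why: Barbier-type magnesium insertion into the allylic chloride and trapping by the borate ester gives the allylboronate, whose allyl unit is degenerate to 1,3-transposition.

**Step 10**
Reactants: 10 enal; 15 allylboronate
Product: 16 (6S,7E,10R)-10-(tert-butyldimethylsilyloxy)-11-fluoro-8,12-dimethyl-4-methylidenetrideca-1,7,11-trien-6-ol
Conditions: (S)-TRIP (5 mol %), toluene, −30 °C; aqueous work-up
Reagents that add atoms: none
Why: chiral phosphoric acid-catalysed allylboration through a chair transition state, the (S)-catalyst being chosen to deliver the 2-substituted allyl group to the Si face of the enal and so set C6 as S under catalyst control.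

**Step 11**
Reactants: 16 secondary allylic alcohol
Product: 17 (6S,7E,10R)-10-(tert-butyldimethylsilyloxy)-11-fluoro-8,12-dimethyl-4-methylidenetrideca-1,7,11-trien-6-yl acetate
Conditions: Ac2O, pyridine, DMAP (cat.), CH2Cl2, rt
Reagents that add atoms: acetic anhydride CC(=O)OC(C)=O
Why: DMAP-catalysed acetylation installs the C6 acetate of the target with retention at C6.

**Step 12**
Reactants: 17 silyl ether acetate
Product: 18 (6S,7E,10R)-11-fluoro-10-hydroxy-8,12-dimethyl-4-methylidenetrideca-1,7,11-trien-6-yl acetate
Conditions: HF·pyridine, pyridine, THF, 0 °C to rt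
Reagents that add atoms: none
Why: buffered fluoride-mediated desilylation frees the C10 hydroxyl while the acetate and the vinyl fluoride are inert.

**Step 13**
Reactants: 19 hex-5-enoic acid
Product: 20 2-bromohex-5-enoic acid (racemic)
Conditions: LiN(i-Pr)2 (2.2 equiv), THF, −78 to 0 °C; CBr4, −78 °C; aqueous HCl
Reagents that add atoms: carbon tetrabromide BrC(Br)(Br)Br
Why: α-bromination of the carboxylic acid dianion by bromine transfer from CBr4; the racemic centre is of no consequence because C12 later becomes a radical and then sp2.

**Step 14**
Reactants: 18 C10 alcohol; 20 2-bromohex-5-enoic acid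
Product: 21 (6S,7E,10R)-6-acetoxy-11-fluoro-8,12-dimethyl-4-methylidenetrideca-1,7,11-trien-10-yl 2-bromohex-5-enoate
Conditions: DCC, DMAP (10 mol %), CH2Cl2, 0 °C to rt
Reagents that add atoms: none
Why: Steglich esterification forms the C18–O bond with retention at C10.

**Step 15**
Reactants: 21 diene ester
Product: 22 (6E,11S,12E,15R)-3-bromo-15-(1-fluoro-2-methylprop-1-en-1-yl)-13-methyl-9-methylidene-2-oxo-1-oxacyclopentadeca-6,12-dien-11-yl acetate (15-membered macrolactone)
Conditions: second-generation Grubbs catalyst (10 mol %), CH2Cl2 (1 mM), 40 °C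
Reagents that add atoms: none
Why: ring-closing metathesis joins the only two monosubstituted alkenes (C1 and C2) with loss of ethene, the 1,1-disubstituted, trisubstituted and tetrasubstituted alkenes being far slower partners.

**Step 16**
Reactants: 22 macrolactone
Product: 24 target CNP0289913.1, via tricyclic β-fluoro lactone 23 (not isolated)
Conditions: (Me3Si)3SiH (1.2 equiv), AIBN (0.2 equiv), PhH (1 mM), 80 °C, syringe-pump addition; then DBU (3 equiv), 50 °C, same flask
Reagents that add atoms: none
Why: The silyl radical abstracts Br from C12; the α-ester radical closes the γ-lactone by 5-exo-trig attack on C11 of the fluoroalkene, the resulting tertiary C15 radical closes the six-membered ring by 6-exo-trig attack on C1 of the C1=C2 alkene (which at the same time creates the 12-membered carbocycle), the C2 radical takes H from the silane, and DBU then removes HF from C11/C12 (E1cB) so that the double bond can only appear between C11 and C12. The closest known reaction types are silane- or stannane-mediated tandem radical cyclisations of α-halo esters and bromoacetals (Ueno–Stork cyclisation) relayed across macrocycles, and the base-induced dehydrofluorination of β-fluoro carbonyl compounds. Regioselectivity of the first closure (C11, not C15) rests on the exo preference, on the gem-dimethyl substitution of C15 and on the small size of fluorine, which unlike chlorine or bromine is not expelled by β-scission from the C15 radical. The second closure needs the C15 radical to add to C1 faster than it is reduced, abstracts an allylic hydrogen or attacks the C7=C8 alkene; slow addition of the weak hydrogen donor at high dilution and the fact that attack on C7=C8 would have to occur at a substituted alkene carbon should secure this. C11 and C12 are stereocentres only transiently (erased on HF loss); the one lasting new stereocentre, C1, is set in a chair-like 6-exo transition state in which the C2–C9 chain, anchored at C10, is expected to stay on the face of C9 and so give 1R, although this facial preference is argued from the ring topology and not proven. The ester must reach its s-cis rotamer before the first closure, which is the reason for 80 °C and syringe-pump addition, and DBU is kept mild to avoid epimerising the γ-position (C10) of the butenolide.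

**Compound list**
1 | triethyl 2-fluoro-2-phosphonoacetate | CCOC(=O)C(F)P(=O)(OCC)OCC | starting material
2 | acetone | CC(C)=O | starting material
3 | ethyl 2-fluoro-3-methylbut-2-enoate | CCOC(=O)C(F)=C(C)C | intermediate
4 | 2-fluoro-3-methylbut-2-en-1-ol | OCC(F)=C(C)C | intermediate
5 | 2-fluoro-3-methylbut-2-enal | O=CC(F)=C(C)C | intermediate
6 | allenylboronic acid pinacol ester | C=C=CB1OC(C)(C)C(C)(C)O1 | starting material
7 | (4R)-5-fluoro-6-methylhept-5-en-1-yn-4-ol | C#CC[C@@H](O)C(F)=C(C)C | intermediate
8 | tert-butyl{[(4R)-5-fluoro-6-methylhept-5-en-1-yn-4-yl]oxy}dimethylsilane | C#CC[C@@H](O[Si](C)(C)C(C)(C)C)C(F)=C(C)C | intermediate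
9 | (2E,5R)-5-(tert-butyldimethylsilyloxy)-6-fluoro-3,7-dimethylocta-2,6-dien-1-ol | OC/C=C(\C)C[C@@H](O[Si](C)(C)C(C)(C)C)C(F)=C(C)C | intermediate
10 | (2E,5R)-5-(tert-butyldimethylsilyloxy)-6-fluoro-3,7-dimethylocta-2,6-dienal | O=C/C=C(\C)C[C@@H](O[Si](C)(C)C(C)(C)C)C(F)=C(C)C | intermediate
11 | 3-chloro-2-(chloromethyl)prop-1-ene | C=C(CCl)CCl | starting material
12 | vinylmagnesium bromide | C=C[Mg]Br | starting material
13 | 2-(chloromethyl)penta-1,4-diene | C=CCC(=C)CCl | intermediate
14 | 2-isopropoxy-4,4,5,5-tetramethyl-1,3,2-dioxaborolane | CC(C)OB1OC(C)(C)C(C)(C)O1 | starting material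
15 | 4,4,5,5-tetramethyl-2-(2-methylidenepent-4-en-1-yl)-1,3,2-dioxaborolane | C=CCC(=C)CB1OC(C)(C)C(C)(C)O1 | intermediate
16 | (6S,7E,10R)-10-(tert-butyldimethylsilyloxy)-11-fluoro-8,12-dimethyl-4-methylidenetrideca-1,7,11-trien-6-ol | C=CCC(=C)C[C@H](O)/C=C(\C)C[C@@H](O[Si](C)(C)C(C)(C)C)C(F)=C(C)C | intermediate
17 | (6S,7E,10R)-10-(tert-butyldimethylsilyloxy)-11-fluoro-8,12-dimethyl-4-methylidenetrideca-1,7,11-trien-6-yl acetate | C=CCC(=C)C[C@H](OC(C)=O)/C=C(\C)C[C@@H](O[Si](C)(C)C(C)(C)C)C(F)=C(C)C | intermediate
18 | (6S,7E,10R)-11-fluoro-10-hydroxy-8,12-dimethyl-4-methylidenetrideca-1,7,11-trien-6-yl acetate | C=CCC(=C)C[C@H](OC(C)=O)/C=C(\C)C[C@@H](O)C(F)=C(C)C | intermediate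
19 | hex-5-enoic acid | C=CCCCC(=O)O | starting material
20 | 2-bromohex-5-enoic acid (racemic) | C=CCCC(Br)C(=O)O | intermediate
21 | (6S,7E,10R)-6-acetoxy-11-fluoro-8,12-dimethyl-4-methylidenetrideca-1,7,11-trien-10-yl 2-bromohex-5-enoate (epimers at the CHBr carbon) | C=CCC(=C)C[C@H](OC(C)=O)/C=C(\C)C[C@@H](OC(=O)C(Br)CCC=C)C(F)=C(C)C | intermediate
22 | 15-membered α-bromo macrolactone: (6E,11S,12E,15R)-3-bromo-15-(1-fluoro-2-methylprop-1-en-1-yl)-13-methyl-9-methylidene-2-oxo-1-oxacyclopentadeca-6,12-dien-11-yl acetate (epimers at C3 of this name = C12) | O=C1O[C@@H](C(F)=C(C)C)C/C(C)=C/[C@@H](OC(C)=O)CC(=C)C/C=C/CCC1Br | intermediate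
23 | tricyclic β-fluoro-γ-lactone: the 11-fluoro-11,12-dihydro derivative of 24 (C11/C12 epimers; C1, C6, C10 as in 24) | C=C1CC[C@@H]2CCC3C(F)([C@@H](C/C(C)=C/[C@@H](OC(C)=O)C1)OC3=O)C2(C)C | intermediate (not isolated)
24 | CNP0289913.1, verticillane-type 18,10-butenolide 6-acetate (1R,6S,7E,10R in the locants above) | C=C1CC[C@@H]2CCC3=C([C@@H](C/C(C)=C/[C@@H](OC(C)=O)C1)OC3=O)C2(C)C | target

**Step count and risks**
Total: 16 steps. Longest linear sequence: 13 steps (steps 1–7, 10–12, 14–16).

Step 16 (most at risk). What may go wrong: the C12 radical is reduced before the ester reaches the s-cis rotamer needed for lactone closure, or the C15 radical is reduced or shifts an allylic hydrogen before the slower 6-exo closure. Fallback: setting out from 22, halide exchange (NaI, acetone; Finkelstein reaction) gives the α-iodo macrolactone F1. An iodine-atom-transfer radical cascade (Bu3SnSnBu3 10 mol %, visible light, PhH, 80 °C) contains no hydrogen donor, so both slow closures can run to completion before the chain is passed on; it gives the tricyclic C2 iodide F2. Reduction of the C–I bond with (Me3Si)3SiH and AIBN then returns to the route at 23, which is treated with DBU as in step 16 to give 24.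

Step 15. What may go wrong: oligomerisation, or ring closure onto the 1,1-disubstituted alkene, at the dilution a 15-membered ring requires. Fallback: setting out from 18 and 20, cross-metathesis (second-generation Hoveyda–Grubbs catalyst, 20 in excess) forms the C1=C2 bond first and gives the seco acid F3. Macrolactonisation at the ester bond (2-methyl-6-nitrobenzoic anhydride, DMAP, Et3N, high dilution; Shiina macrolactonisation) then returns to the route at 22, and step 14 is no longer needed.

Step 4. What may go wrong: low enantioselectivity with the small, electron-poor α-fluoro enal, or induction in the opposite sense. Fallback: setting out from 5 and 6, an achiral acid-catalysed propargylboration ((PhO)2P(O)OH cat., toluene) gives the racemic alcohol F4. Lipase-catalysed acylation (Burkholderia cepacia lipase, vinyl acetate), which by the usual size rule for secondary alcohols is expected to acylate the R enantiomer faster, gives the (R)-acetate F5. F5 is separated from the unreacted S alcohol and methanolysed (K2CO3, MeOH) to return to the route at 7.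

**Further compounds**
F1 | step 16 | α-iodo macrolactone (iodine in place of bromine in 22) | O=C1O[C@@H](C(F)=C(C)C)C/C(C)=C/[C@@H](OC(C)=O)CC(=C)C/C=C/CCC1I
F2 | step 16 | tricyclic C2 iodide (2-iodo derivative of 23; epimers at C2, C11, C12) | C=C1CC(I)[C@@H]2CCC3C(F)([C@@H](C/C(C)=C/[C@@H](OC(C)=O)C1)OC3=O)C2(C)C
F3 | step 15 | seco acid: (5E,10S,11E,14R)-10-acetoxy-2-bromo-15-fluoro-14-hydroxy-12,16-dimethyl-8-methylideneheptadeca-5,11,15-trienoic acid | OC(=O)C(Br)CC/C=C/CC(=C)C[C@H](OC(C)=O)/C=C(\C)C[C@@H](O)C(F)=C(C)C
F4 | step 4 | racemic 5-fluoro-6-methylhept-5-en-1-yn-4-ol | C#CCC(O)C(F)=C(C)C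
F5 | step 4 | (4R)-5-fluoro-6-methylhept-5-en-1-yn-4-yl acetate | C#CC[C@@H](OC(C)=O)C(F)=C(C)C
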